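Compound numbers 1–26 are those fixed in the steps below. Atom numbers are the labdane numbers of the target (C16 = methyl on C13, C17 = methyl on C8, C18/C19 on C4, C20 on C10).

## Analysis of the target

The target is a tetracyclic, rearranged labdane. Ring A (C1–C5, C10; gem-dimethyl at C4) and ring B (C5–C10; 6-acetoxy-7-ketone) form a trans-decalin. The C8–C9 edge of ring B carries a cyclobutane (ring C: C8, C9, C14, C15), and C9–C14 is shared with a cyclopentane (ring D: C9, C11–C14) that bears the tertiary C13 carbinol.

There are seven stereocentres. C5 (H α) and C10 (CH3 β) belong to the normal labdane series. C8 (CH3 β) and C9 (C11 β, C14 α) place the cyclobutane on the α face of ring B, anti to the angular methyl. C14 has its hydrogen on the side of C10 (cis-fused bicyclo[3.2.0]heptane). C13 is S, with OH on the convex face of that bicycle (cis to H14) and its methyl towards C15. C6 carries the acetate β: axial and syn to the methyl groups on C4, C8 and C10.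

C8, C9 and C10 are three contiguous quaternary carbons; with C4 and C13, five skeletal carbons bear no hydrogen. The sensitive parts are:
- the axial α-acetoxy ketone (epimerisation at C6 to the equatorial isomer, acyl migration or elimination under base or acid);
- the tertiary alcohol (dehydration);
- the cyclobutane, which is α to the C7 carbonyl and, whenever C13 is a ketone, lies inside a 1,5-dicarbonyl array whose retro-Michael opening would break C8–C9.

The main difficulty is the C8–C9 bond. It joins two quaternary carbons inside a four-membered ring next to a third quaternary centre, where ionic or organometallic bond formation is severely hindered. The second difficulty is the C6 oxygen on the shielded β face.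

The strategy rests on one structural feature. Rings B and C share an eight-membered periphery, C5–C6–C7–C8–C15–C14–C9–C10, in which C8–C9 is the only transannular bond. Opening that bond and placing double bonds at C8=C15 and C9=C14 gives a ring A–fused cis,cis-cycloocta-2,4-dienone whose diene termini are C8 and C9. A 4π electrocyclisation then restores ring B and the four-membered ring in one event.

## Retrosynthetic reasoning

**C5–H and C6–H (26 ⇒ 25).** The last step adds only two hydrogens: the target is traced back to the enol acetate 25 (C5=C6, the acetate of a diosphenol). Oxygen cannot be brought to C6 from the β face, which is covered by three axial methyl groups. Hydrogen, however, can be added to C5=C6 from the open α face, and this leaves the acetate axial and the ring fusion trans. The step stands last because the product is the most acid- and base-sensitive compound of the route. The forward reaction has to achieve syn addition to a hindered tetrasubstituted alkene from below.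

**C13–O and C13–C16 (25 ⇒ 24 ⇒ 23).** The tertiary alcohol is taken back to the exocyclic methylene compound 24 and this to the ketone 23. A methyl nucleophile added to 23 would enter from the more accessible face and leave OH on the hindered one, the opposite of what is needed. Markovnikov hydration through a planar C13 radical delivers oxygen to the accessible face instead. The methylenation must be non-basic and ketone-selective.

**C13 dioxolane and the C6 oxygen (23 ⇒ 22 ⇒ 21 ⇒ 19).** The enol acetate is traced through the diosphenol 21 to the ring-B ketone 19, whose only enolisable position is C6 (C8 is quaternary). This oxidation is placed before the C13 carbonyl is unmasked. When 23 appears, C7 is then already a hindered, cross-conjugated enone, so no free 7,13-dione, with its retro-Michael risk across C8–C9, is ever formed. The methylenation also meets only one saturated ketone.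

**C14–H (19 ⇒ 18).** The cyclobutane comes from the cyclobutene 18 by hydrogenation, which also sets C14. The strained alkene is reduced directly after it is formed.

**C8–C9 (18 ⇒ 17).** This is the key disconnection. Cutting the transannular bond gives the dienone 17. Both quaternary centres are then formed in a unimolecular pericyclic step that needs no reagent at the congested carbons, and ring B and ring C appear together. The forward reaction must close in the sense that puts the four-membered ring on the α face.

**C8=C15 (17 ⇒ 16).** The eight-membered ring is opened at its only non-ring-fused double bond. The forward step is ring-closing metathesis between an isopropenyl ketone and the vinyl group of a diene. C6 and C9 are trans-diequatorial on ring A and hold the two olefins close.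

**C7–C8 and C14–C15 (16 ⇒ 14 + 15; 14 ⇒ 12 + 13; 12 ⇒ 11 ⇒ 9).** The isopropenyl group (C8, C17) is added as the Grignard reagent 15 to a Weinreb amide. The vinyl group (C15) comes from the stannane 13 by cross-coupling with the bromide 12. The bromide is made from the cyclopentenone 9 by α-bromination and ketalisation. The ketal is introduced at the bromo-enone stage, where the double bond does not migrate.

**C9=C14 (9 ⇒ 8 ⇒ 7).** Ring D is disconnected by an aldol condensation of the 1,4-diketone in 7. Five is the only feasible ring size, and the C7 carboxylate is inert while the ring forms.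

**Excision of C8 from a decalin (7 ⇒ 5).** The keto acid 7 is the product of oxidative cleavage of the enone 5: C7–C8 and C8–C9 are cut, C8 leaves with its methyl group, C7 becomes the carboxyl carbon and C9 the ketone. The decalin supplies ring A with C5 and C10 in the right absolute configuration, so no asymmetric step is needed.

**5 ⇒ 4 ⇒ 3 ⇒ 2 ⇒ 1.** The tetrasubstituted enone is reached without ambiguity from the exocyclic alkene of 2 (allylic hydroxylation at C7, oxidation, migration of the double bond into conjugation). Ketone 2 is the known permanganate degradation product of manool (1).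

## Alternatives that were turned down

**Alternative 1: Diels–Alder construction of ring B.**
- Disconnection: C7–C8 and C9–C10. The silyloxydiene A1 (C7=C6–C5=C10) would add to the cyclobutene ester A2 (C8=C9), under Lewis acid or pressure, to give the bicyclo[4.2.0]octene A3.
- For it: it is convergent, forms two bonds and three stereocentres (C8, C9, C10) at once, and uses the strain of A2 as driving force. The regiochemistry is matched (the nucleophilic diene terminus C7 meets C8, β to the ester). The four-membered ring is present from the start, so no late strained-ring closure is needed. On convergence and bond count it is stronger than the chosen route.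
- Against it: the C9–C10 bond would join two fully substituted carbons while C8 also becomes quaternary. A2 is a tetrasubstituted dienophile, and the C10 terminus of A1 carries two substituents, one of which must point inward and disfavours the s-cis conformer. A Lewis acid strong enough to force the reaction would probably turn it into a stepwise Mukaiyama–Michael addition or cleave the enol silane and the ketal. After A3, ring A must still be closed onto C5, the oxygen sits at C6 and not at C7, and a carbon has to be inserted between the ester and the side-chain ketal to make ring D.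
- Comparison: the chosen closure makes only one bond, but it is unimolecular and indifferent to congestion. It delivers rings A, B and D complete, with the ketone at C7.

**Alternative 2: carbenoid C–H insertion to the spiro centre.**
- Disconnection: C9–C14 (ring D). With Rh2(OAc)4 the diazo keto ester A4 would insert its carbenoid carbon into the tertiary C9–H bond, with retention, to give the spiro keto ester A5.
- For it: five-membered-ring formation by insertion into a tertiary C–H bond is dependable and stereospecific. The C8–C9 bond already exists in a decalin, and the C13 carbonyl arrives in place. As a single reaction it is better precedented than the photoclosure.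
- Against it: the C9–H bond lies between two quaternary carbons (C8, C10) and is deactivated by the β-carbonyl. Insertion into the C–H bonds next to the silyl ether oxygen, or ylide formation at the C7 ketone, may compete. The cyclobutane is still missing after A5. Closing C14–C15 by enolate alkylation would have to beat O-alkylation to a six-membered ring, and a decarboxylation would follow.
- Comparison: the chosen route creates the four-membered ring and ring B in the same step and needs no ester to be removed.

**Alternative 3: Wolff ring contraction.**
- Disconnection: C14–C15. Photolysis of the fused diazocyclopentanone A6 in methanol would contract the five-membered ketone ring to the cyclobutane ester A7.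
- For it: ring contraction of α-diazocyclopentanones is the classical, reliable entry to congested cyclobutanes. The precursor is a strain-free 5/5-fused system whose ring-fusion centres can be set under thermodynamic control, and the carbene has no adjacent hydrogen to shift. As a key step it is safer than the electrocyclisation, and this is conceded.
- Against it: the ester carbon on C15 is not in the target and costs a hydrolysis and a radical decarboxylation. Diazo transfer next to the quaternary C8 needs prior activation of a hindered ketone. The precursor A6 must already contain the C8–C9 bond between two quaternary carbons, so the central problem is only moved upstream.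
- Comparison: the chosen strategy forms that bond in the key step itself, is an isomerisation with no sacrificial atoms, and needs only a hydrogenation afterwards to reach the saturated core.

Key step: step 13

Remark on the chemistry: (+)-manool (1) is taken as a commercial natural diterpene alcohol. Only its C5 and C10 centres are used; C13 and C9 are destroyed on the way. The methyl carbon of the side-chain ketone of 2 becomes C14 of the target.

## Steps

Step 1
Reactants: 1 (+)-manool, (13R)-labda-8(17),14-dien-13-ol
Product: 2 14,15-dinorlabd-8(17)-en-13-one
Conditions: KMnO4, acetone/H2O, 0 °C → rt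
Reagents that add atoms: none
Why: Permanganate cleavage of a vinyl carbinol: dihydroxylation of the monosubstituted C14=C15 bond and cleavage of the resulting triol leave the C13 methyl ketone (its oxygen is the former hydroxyl oxygen); the hindered 1,1-disubstituted 8(17)-alkene reacts more slowly, so the oxidant is added in portions in the cold. No stereocentre is formed.

Step 2
Reactants: 2 14,15-dinorlabd-8(17)-en-13-one
Product: 3 7α-hydroxy-14,15-dinorlabd-8(17)-en-13-one
Conditions: SeO2 (cat.), t-BuOOH, CH2Cl2, rt
Reagents that add atoms: selenium dioxide, O=[Se]=O (oxygen carrier, regenerated by tert-butyl hydroperoxide, CC(C)(C)OO)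
Why: Allylic hydroxylation by SeO2 (ene reaction, then [2,3]-sigmatropic shift) of the exocyclic alkene; of the two allylic positions the ring CH2 (C7) reacts in preference to the tertiary C9–H. The axial 7α-alcohol is expected, but its configuration is irrelevant because it is oxidised next.

Step 3
Reactants: 3 7α-hydroxy-14,15-dinorlabd-8(17)-en-13-one
Product: 4 14,15-dinorlabd-8(17)-ene-7,13-dione
Conditions: Dess–Martin periodinane, CH2Cl2, rt
Reagents that add atoms: none
Why: Dess–Martin oxidation of a secondary allylic alcohol to the α-methylene ketone under neutral conditions; the side-chain ketone is inert.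

Step 4
Reactants: 4 14,15-dinorlabd-8(17)-ene-7,13-dione
Product: 5 14,15-dinorlabd-8-ene-7,13-dione
Conditions: RhCl3·3H2O (cat.), EtOH, 80 °C
Reagents that add atoms: none
Why: Rhodium-hydride mediated migration of an exocyclic α-methylene double bond into the ring (hydrometalation at C17/C8, β-hydride elimination from C9) gives the tetrasubstituted conjugated enone, the thermodynamic isomer. C5 and C10 are not affected.

Step 5
Reactants: 5 14,15-dinorlabd-8-ene-7,13-dione
Product: 7 2-[(1S,2S)-2,6,6-trimethyl-2-(4-oxopentanoyl)cyclohexyl]acetic acid, via seco-tetraketone 6 (not isolated)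
Conditions: O3, EtOAc/AcOH, −20 °C; then 30 % H2O2, H2O, rt
Reagents that add atoms: ozone, O=[O+][O-]; hydrogen peroxide, OO
Why: Ozonolysis of an α,β-unsaturated ketone with oxidative work-up, the classical enone-to-keto-acid degradation: O3 cleaves C8=C9 to the C9 ketone and a C7/C8 α-dicarbonyl unit (6), which H2O2 cleaves between C7 and C8. C8 and C17 are lost, C7 becomes the carboxyl carbon and the side chain is now a 1,4-diketone; C5 is β to the carboxyl group and cannot epimerise.

Step 6
Reactants: 7 2-[(1S,2S)-2,6,6-trimethyl-2-(4-oxopentanoyl)cyclohexyl]acetic acid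
Product: 8 2-[(1S,2S)-2,6,6-trimethyl-2-(3-oxocyclopent-1-en-1-yl)cyclohexyl]acetic acid
Conditions: KOH, EtOH/H2O, reflux; then HCl
Reagents that add atoms: none
Why: Intramolecular aldol condensation of a 1,4-diketone to a cyclopentenone: the methyl carbon of the C13 ketone (C14) attacks the C9 ketone, five being the only possible ring size, and dehydration fixes C9=C14. The carboxylate is inert to base, which is why the ring is closed before the acid is converted into an amide that could undergo Claisen condensation with C11.

Step 7
Reactants: 8 2-[(1S,2S)-2,6,6-trimethyl-2-(3-oxocyclopent-1-en-1-yl)cyclohexyl]acetic acid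
Product: 9 N-methoxy-N-methyl-2-[(1S,2S)-2,6,6-trimethyl-2-(3-oxocyclopent-1-en-1-yl)cyclohexyl]acetamide
Conditions: MeNHOMe·HCl, EDC·HCl, i-Pr2NEt, CH2Cl2, 0 °C → rt
Reagents that add atoms: N,O-dimethylhydroxylamine hydrochloride, CNOC.Cl
Why: Carbodiimide amidation to the Weinreb amide, which will later stop a Grignard addition at the ketone stage; the β,β-disubstituted enone does not add the amine.

Step 8
Reactants: 9 N-methoxy-N-methyl-2-[(1S,2S)-2,6,6-trimethyl-2-(3-oxocyclopent-1-en-1-yl)cyclohexyl]acetamide
Product: 11 2-[(1S,2S)-2-(2-bromo-3-oxocyclopent-1-en-1-yl)-2,6,6-trimethylcyclohexyl]-N-methoxy-N-methylacetamide, via dibromide 10 (not isolated)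
Conditions: Br2, CH2Cl2, 0 °C; then Et3N, rt
Reagents that add atoms: bromine, BrBr
Why: α-Bromination of an enone by addition–elimination: Br2 adds across C9=C14 and Et3N removes HBr through the C14 enolate. This is preferred to iodine/pyridine, whose mechanism needs nucleophilic attack at the fully substituted β-carbon C9.

Step 9
Reactants: 11 2-[(1S,2S)-2-(2-bromo-3-oxocyclopent-1-en-1-yl)-2,6,6-trimethylcyclohexyl]-N-methoxy-N-methylacetamide
Product: 12 2-[(1S,2S)-2-(6-bromo-1,4-dioxaspiro[4.4]non-6-en-7-yl)-2,6,6-trimethylcyclohexyl]-N-methoxy-N-methylacetamide
Conditions: HOCH2CH2OH, TsOH·H2O (cat.), benzene, reflux, Dean–Stark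
Reagents that add atoms: ethylene glycol, OCCO
Why: Acid-catalysed dioxolane formation with azeotropic removal of water; 2-bromo-enones ketalise without migration of the double bond. The ketal removes the cyclopentenone chromophore before the photolysis and masks C13 until step 17.

Step 10
Reactants: 12 2-[(1S,2S)-2-(6-bromo-1,4-dioxaspiro[4.4]non-6-en-7-yl)-2,6,6-trimethylcyclohexyl]-N-methoxy-N-methylacetamide; 13 tributyl(vinyl)stannane
Product: 14 2-[(1S,2S)-2-(6-ethenyl-1,4-dioxaspiro[4.4]non-6-en-7-yl)-2,6,6-trimethylcyclohexyl]-N-methoxy-N-methylacetamide
Conditions: Pd(PPh3)4 (5 mol %), CuI (10 mol %), CsF, DMF, 50 °C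
Reagents that add atoms: tributyl(vinyl)stannane (13), C=C[Sn](CCCC)(CCCC)CCCC
Why: Stille coupling of an alkenyl bromide with a vinylstannane at zerovalent palladium; CuI and CsF speed up transmetalation at the congested tetrasubstituted alkene. The step adds C15 and completes the C9=C14–C15 diene.

Step 11
Reactants: 14 2-[(1S,2S)-2-(6-ethenyl-1,4-dioxaspiro[4.4]non-6-en-7-yl)-2,6,6-trimethylcyclohexyl]-N-methoxy-N-methylacetamide; 15 isopropenylmagnesium bromide
Product: 16 1-[(1S,2S)-2-(6-ethenyl-1,4-dioxaspiro[4.4]non-6-en-7-yl)-2,6,6-trimethylcyclohexyl]-3-methylbut-3-en-2-one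
Conditions: THF, −20 → 0 °C; then cold aq. NH4Cl
Reagents that add atoms: isopropenylmagnesium bromide (15), CC(=C)[Mg]Br
Why: Weinreb ketone synthesis: the magnesium chelate of the adduct survives until the mild quench, so one isopropenyl group is added and the C7 ketone with C8 and C17 is in place; dioxolane and diene are inert to the Grignard reagent. The enone is used at once.

Step 12
Reactants: 16 1-[(1S,2S)-2-(6-ethenyl-1,4-dioxaspiro[4.4]non-6-en-7-yl)-2,6,6-trimethylcyclohexyl]-3-methylbut-3-en-2-one
Product: 17 ring A–fused cis,cis-cycloocta-2,4-dienone (C7 ketone; C8(CH3)=C15 and C14=C9; ring D with C13 dioxolane; 5α-H; 10β-CH3)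
Conditions: second-generation Grubbs catalyst RuCl2(H2IMes)(PCy3)(=CHPh) (10 mol %), toluene (1 mM), 80 °C, Ar sparge
Reagents that add atoms: none
Why: Ring-closing metathesis: the ruthenium alkylidene loads on the monosubstituted vinyl group and closes onto the isopropenyl ketone with loss of ethylene; an eight-membered ring can hold only the Z-configured C8=C15 bond. The trans-diequatorial C6 and C9 branches on the chair of ring A hold the olefins close, and high dilution with ethylene removal counters oligomerisation.

Step 13
Reactants: 17 ring A–fused cis,cis-cycloocta-2,4-dienone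
Product: 18 tetracyclic cyclobutene (C8–C9 bond; C14=C15; 8β-CH3; C11 β on C9; four-membered ring on the α face; C7 ketone; C13 dioxolane)
Conditions: hν (365 nm), degassed cyclohexane (2 mM), 10 °C
Reagents that add atoms: none
Why: Excitation of the dienone leads to bonding between the diene termini C8 and C9 with a new C14=C15 double bond, a 4π electrocyclisation that is photochemically allowed in the disrotatory sense; a path through photoisomerisation of C8=C15 and thermal conrotatory closure of the strained isomer would end in the same cis-fused product. The closest known reaction type is the photochemical valence isomerisation of cis,cis-cycloocta-1,3-dienes and of cyclic 2,4-dienones to bicyclic cyclobutenes, including cases where a methyl-bearing α-carbon becomes quaternary. The cyclobutene is closed by 1,4-bonding within the diene, and ring B results from the same bond because it divides the eight-membered ring transannularly into a six- and a four-membered ring; the process is pericyclic, so rules for ionic ring closure do not apply. At C8 and C9 the cis ring fusion (C7 and C10 on the same face of the cyclobutene) follows from the Z geometry of both double bonds and the disrotatory motion. Their configuration relative to C5 and C10 is the selectivity that the step needs (torquoselectivity): the chair of ring A holds C6 and C9 equatorial, and the bridge C14–C15=C8 can span them only on the α face, because on the β face it would have to pass over the axial C10 methyl. Closure from this conformer turns C14 and C15 down and the C8 methyl and C11 up. Two fully substituted termini are tolerated because no reagent has to reach them. Long-wavelength light and high dilution are used so that the β,γ-unsaturated ketone product is not photolysed further (1,3-acyl shift) and bimolecular [2+2] addition is suppressed; the solution is taken directly into step 14.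

Step 14
Reactants: 18 tetracyclic cyclobutene
Product: 19 tetracyclic cyclobutane ketone (C14–C15 saturated; H14 on the side of C10; C7 ketone; C13 dioxolane)
Conditions: H2 (1 atm), Pd/C (5 %), EtOAc, 0 °C → rt
Reagents that add atoms: none
Why: Heterogeneous syn-hydrogenation of a strained cyclobutene: hydrogen adds to the face of C14=C15 that bears C10 and C7, towards which the pyramidalised C14 is exposed because ring D pulls C13 to the other face, so the cis-fused bicyclo[3.2.0]heptane forms and C14 is set. The double bond cannot migrate, since C8, C9 and C13 carry no hydrogen.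

Step 15
Reactants: 19 tetracyclic cyclobutane ketone
Product: 21 diosphenol (6-hydroxy-5-en-7-one; C13 dioxolane), via 6α-hydroperoxide 20 (not isolated)
Conditions: KOt-Bu, O2 (1 atm), t-BuOH/THF, 0 °C → rt; then AcOH
Reagents that add atoms: dioxygen, O=O
Why: Base-mediated autoxidation of a ketone to a diosphenol: the only possible enolate (towards C6, C8 being quaternary) traps O2, the hydroperoxide 20 loses hydroxide to give the α-dicarbonyl tautomer of 21, and this enolises towards C5. The C5 stereocentre is erased on purpose and is reset in step 20; the dioxolane is stable to base.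

Step 16
Reactants: 21 diosphenol
Product: 22 diosphenol acetate (6-acetoxy-5-en-7-one; C13 dioxolane)
Conditions: Ac2O, pyridine, DMAP (cat.), CH2Cl2, 0 °C → rt
Reagents that add atoms: acetic anhydride, CC(=O)OC(C)=O
Why: O-Acetylation of the acidic enol hydroxyl; it introduces the acetate of the target and turns C7 into a hindered, cross-conjugated enone carbonyl for the next three steps.

Step 17
Reactants: 22 diosphenol acetate
Product: 23 6-acetoxy-5-ene-7,13-dione (C13 ketone free)
Conditions: TsOH·H2O (cat.), THF/H2O, rt
Reagents that add atoms: water, O
Why: Acid-catalysed hydrolysis of the dioxolane; the enol acetate survives dilute acid at room temperature. C14 is α to the new ketone, but only the cis ring fusion is free of extra strain, so it is not at risk.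

Step 18
Reactants: 23 6-acetoxy-5-ene-7,13-dione
Product: 24 6-acetoxy-13-methylene-5-en-7-one
Conditions: Zn, CH2Br2, TiCl4, THF/CH2Cl2, 0 °C → rt
Reagents that add atoms: dibromomethane, BrCBr
Why: Takai–Lombardo methylenation with the zinc/titanium methylene reagent: it is non-basic (no enolisation at C12 or C14, no attack on the enol acetate) and reacts with the unhindered saturated C13 ketone, not with the tetrasubstituted enone carbonyl at C7. It adds C16.

Step 19
Reactants: 24 6-acetoxy-13-methylene-5-en-7-one
Product: 25 (13S)-6-acetoxy-13-hydroxy-13-methyl-5-en-7-one (OH cis to H14)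
Conditions: Co(acac)2 (20 mol %), PhSiH3, O2 (1 atm), THF, rt
Reagents that add atoms: dioxygen, O=O
Why: Mukaiyama hydration: a cobalt hydride transfers a hydrogen atom to the CH2 terminus, and the tertiary C13 radical is captured by O2 on the convex face of the cis-bicyclo[3.2.0]heptane, away from the cyclobutane CH2; the silane reduces the O–O bond. This places OH cis to H14 and the methyl towards C15 as in the target. The tetrasubstituted acetoxy-enone is not a substrate for hydrogen-atom transfer under these conditions.

Step 20
Reactants: 25 (13S)-6-acetoxy-13-hydroxy-13-methyl-5-en-7-one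
Product: 26 CNP0330581.1 (6β-acetoxy-13-hydroxy-7-ketone; 5α-H)
Conditions: H2 (5 bar), Pd/C (10 %), EtOAc, rt
Reagents that add atoms: none
Why: Heterogeneous syn-hydrogenation of the enol acetate double bond C5=C6 that is conjugated to the C7 ketone. Both hydrogens are delivered to the α face, opposite the three β-axial methyl groups on C4, C8 and C10, which sets 5α-H (trans A/B) and 6α-H, that is the axial 6β-acetate. The neutral medium avoids epimerisation at C6 and leaves the tertiary alcohol untouched.

## Compound list

1 | (+)-manool, (13R)-labda-8(17),14-dien-13-ol | C=C[C@](C)(O)CC[C@H]1C(=C)CC[C@@H]2[C@]1(C)CCCC2(C)C | starting material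
2 | 14,15-dinorlabd-8(17)-en-13-one | CC(=O)CC[C@H]1C(=C)CC[C@@H]2[C@]1(C)CCCC2(C)C | intermediate
3 | 7α-hydroxy-14,15-dinorlabd-8(17)-en-13-one | CC(=O)CC[C@H]1C(=C)[C@H](O)C[C@@H]2[C@]1(C)CCCC2(C)C | intermediate
4 | 14,15-dinorlabd-8(17)-ene-7,13-dione | CC(=O)CC[C@H]1C(=C)C(=O)C[C@@H]2[C@]1(C)CCCC2(C)C | intermediate
5 | 14,15-dinorlabd-8-ene-7,13-dione | CC(=O)CCC1=C(C)C(=O)C[C@@H]2[C@]1(C)CCCC2(C)C | intermediate
6 | 14,15-dinor-8,9-secolabdane-7,8,9,13-tetraone (5α-H, 10β-CH3) | CC(=O)CCC(=O)[C@@]1(C)CCCC(C)(C)[C@@H]1CC(=O)C(C)=O | intermediate (not isolated)
7 | 2-[(1S,2S)-2,6,6-trimethyl-2-(4-oxopentanoyl)cyclohexyl]acetic acid | CC(=O)CCC(=O)[C@@]1(C)CCCC(C)(C)[C@@H]1CC(=O)O | intermediate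
8 | 2-[(1S,2S)-2,6,6-trimethyl-2-(3-oxocyclopent-1-en-1-yl)cyclohexyl]acetic acid | O=C1CCC(=C1)[C@@]2(C)CCCC(C)(C)[C@@H]2CC(=O)O | intermediate
9 | N-methoxy-N-methyl-2-[(1S,2S)-2,6,6-trimethyl-2-(3-oxocyclopent-1-en-1-yl)cyclohexyl]acetamide | O=C1CCC(=C1)[C@@]2(C)CCCC(C)(C)[C@@H]2CC(=O)N(C)OC | intermediate
10 | 2-[(1S,2S)-2-(1,2-dibromo-3-oxocyclopentyl)-2,6,6-trimethylcyclohexyl]-N-methoxy-N-methylacetamide (anti-dibromide, both faces; the two C–Br centres are left open) | O=C1CCC(Br)(C1Br)[C@@]2(C)CCCC(C)(C)[C@@H]2CC(=O)N(C)OC | intermediate (not isolated)
11 | 2-[(1S,2S)-2-(2-bromo-3-oxocyclopent-1-en-1-yl)-2,6,6-trimethylcyclohexyl]-N-methoxy-N-methylacetamide | O=C1CCC(=C1Br)[C@@]2(C)CCCC(C)(C)[C@@H]2CC(=O)N(C)OC | intermediate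
12 | 2-[(1S,2S)-2-(6-bromo-1,4-dioxaspiro[4.4]non-6-en-7-yl)-2,6,6-trimethylcyclohexyl]-N-methoxy-N-methylacetamide | BrC1=C(CCC12OCCO2)[C@@]3(C)CCCC(C)(C)[C@@H]3CC(=O)N(C)OC | intermediate
13 | tributyl(vinyl)stannane | C=C[Sn](CCCC)(CCCC)CCCC | starting material
14 | 2-[(1S,2S)-2-(6-ethenyl-1,4-dioxaspiro[4.4]non-6-en-7-yl)-2,6,6-trimethylcyclohexyl]-N-methoxy-N-methylacetamide | C=CC1=C(CCC12OCCO2)[C@@]3(C)CCCC(C)(C)[C@@H]3CC(=O)N(C)OC | intermediate
15 | isopropenylmagnesium bromide | CC(=C)[Mg]Br | starting material
16 | 1-[(1S,2S)-2-(6-ethenyl-1,4-dioxaspiro[4.4]non-6-en-7-yl)-2,6,6-trimethylcyclohexyl]-3-methylbut-3-en-2-one | C=CC1=C(CCC12OCCO2)[C@@]3(C)CCCC(C)(C)[C@@H]3CC(=O)C(C)=C | intermediate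
17 | ring A–fused cis,cis-cycloocta-2,4-dienone (C7 ketone, C8(CH3)=C15, C14=C9, C13 dioxolane, 5α-H, 10β-CH3) | C1C(=O)/C(C)=C\C2=C(CCC23OCCO3)[C@@]2(C)CCCC(C)(C)[C@H]12 | intermediate (key-step precursor)
18 | tetracyclic cyclobutene (C8–C9 bond, C14=C15, 8β-CH3, cyclobutene α, C7 ketone, C13 dioxolane) | C1C(=O)[C@@]2(C)C=C3[C@@]2(CCC34OCCO4)[C@@]2(C)CCCC(C)(C)[C@H]12 | intermediate (key-step product)
19 | tetracyclic cyclobutane ketone (H14 on the side of C10, C7 ketone, C13 dioxolane) | C1C(=O)[C@@]2(C)C[C@H]3[C@@]2(CCC34OCCO4)[C@@]2(C)CCCC(C)(C)[C@H]12 | intermediate
20 | 6α-hydroperoxide of 19 | OO[C@H]1C(=O)[C@@]2(C)C[C@H]3[C@@]2(CCC34OCCO4)[C@@]2(C)CCCC(C)(C)[C@H]12 | intermediate (not isolated)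
21 | diosphenol: 6-hydroxy-5-en-7-one, C13 dioxolane | OC1=C2C(C)(C)CCC[C@]2(C)[C@@]3(CCC4(OCCO4)[C@H]3C5)[C@@]5(C)C1=O | intermediate
22 | diosphenol acetate: 6-acetoxy-5-en-7-one, C13 dioxolane | CC(=O)OC1=C2C(C)(C)CCC[C@]2(C)[C@@]3(CCC4(OCCO4)[C@H]3C5)[C@@]5(C)C1=O | intermediate
23 | 6-acetoxy-5-ene-7,13-dione | CC(=O)OC1=C2C(C)(C)CCC[C@]2(C)[C@@]3(CCC(=O)[C@H]3C5)[C@@]5(C)C1=O | intermediate
24 | 6-acetoxy-13-methylene-5-en-7-one | CC(=O)OC1=C2C(C)(C)CCC[C@]2(C)[C@@]3(CCC(=C)[C@H]3C5)[C@@]5(C)C1=O | intermediate
25 | (13S)-6-acetoxy-13-hydroxy-13-methyl-5-en-7-one | CC(=O)OC1=C2C(C)(C)CCC[C@]2(C)[C@@]3(CC[C@](C)(O)[C@H]3C5)[C@@]5(C)C1=O | intermediate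
26 | CNP0330581.1 | CC(=O)O[C@@H]1C(=O)[C@@]2(C)C[C@H]3[C@@]2(CC[C@]3(C)O)[C@@]2(C)CCCC(C)(C)[C@H]12 | target

## Step count and least certain steps

Total step count: 20. Longest linear sequence: 20 steps (1 → 26); 13 and 15 are purchased.

**Step 13 (key step).** The most likely failure is closure through the other tub conformer, which would put the cyclobutene on the β face. Also possible are diversion of the excited dienone into bimolecular cycloaddition after E/Z isomerisation of C8=C15, and secondary photolysis of the β,γ-unsaturated ketone product. The reason is that the sense of closure is set only by the conformational preference of a flexible eight-membered ring, and the product itself absorbs light.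
Fallback (sets out from 5, returns at 25): vinylmagnesium bromide in THF at −78 °C should add to the unhindered C13 methyl ketone of 5, and not to the tetrasubstituted C7 enone, to give 13-hydroxylabda-8,14-dien-7-one F1 as both C13 epimers. Irradiation at 350 nm should then effect the intramolecular enone–alkene [2+2] photocycloaddition (C9–C14 first, five-membered ring, α face) and give, after chromatographic removal of the C13 epimer, the tetracyclic hydroxy ketone F2. Autoxidation as in step 15 should give the diosphenol carbinol F3, and acetylation as in step 16 gives 25. This fallback gives up control of C13.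

**Step 12.** The likely failure is that the catalyst, resting as the conjugated vinyl-alkylidene at C15, does not engage the 1,1-disubstituted electron-poor olefin. Oligomerisation through the vinyl groups, or a thermal intramolecular [4+2] addition of the isopropenyl ketone to the diene at 80 °C, would then take over.
Fallback (sets out from 14, returns at 17): Lemieux–Johnson cleavage (OsO4 cat., NaIO4, 2,6-lutidine) of the monosubstituted vinyl group should give the enal F4. Olefination with the ylide from (1-iodoethyl)triphenylphosphonium iodide and NaN(SiMe3)2 should give the (Z)-iodoalkene F5. i-Bu2AlH at −78 °C should reduce the Weinreb amide to the aldehyde F6. A Nozaki–Hiyama–Kishi cyclisation (CrCl2, NiCl2 cat., DMSO, high dilution) would form C7–C8 and give the cyclic dienol F7 as C7 epimers, and Dess–Martin oxidation gives 17.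

**Step 20.** The likely failures are incomplete reduction or hydrogen uptake from the β face, because C5=C6 is tetrasubstituted and flanked by two quaternary carbons. Hydrogenolysis of the enol C–O bond is the side process to watch.
Fallback (sets out from 25, returns at 26): conjugate reduction by hydrogen-atom transfer with Mn(dpm)3, tris(dipivaloylmethanato)manganese (cat.), and PhSiH3 in i-PrOH. Here a small metal hydride in solution delivers a hydrogen atom to C5, and the C6 radical or enolate is quenched from the open α face, so no adsorption of the alkene on a surface is needed. No new compound is formed (F0).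

**Step 19.** The likely failure is poor or reversed facial selectivity in the capture of the C13 radical by oxygen. The convex face of ring D, normally the open one, also faces C10 and the C1 methylene of ring A.
Fallback (sets out from 23, returns at 25): the stereocomplementary direct addition of a methyl nucleophile to the C13 ketone, with MeCeCl2 (from MeLi and CeCl3) in THF at −78 °C, where a ketone reacts far faster than the enol ester. The methyl group then enters from whichever face proved more accessible and leaves OH on the other. No new compound is formed (F0).

**Step 15.** The likely failure is over-oxidation of the diosphenolate by excess oxygen, with cleavage of ring B.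
Fallback (sets out from 19, returns at 21): LiN(i-Pr)2 and Me3SiCl should give the silyl enol ether F8. Rubottom oxidation (mCPBA, then dilute acid) should give the 6α-hydroxy ketone F9 by attack on the α face. Dess–Martin oxidation gives the α-dicarbonyl tautomer, which enolises to 21.

## Further compounds

F1 | step 13 | 13-hydroxylabda-8,14-dien-7-one (both C13 epimers) | C=CC(C)(O)CCC1=C(C)C(=O)C[C@@H]2[C@]1(C)CCCC2(C)C
F2 | step 13 | tetracyclic (13S)-13-hydroxy-7-ketone (26 without the acetoxy group) | C1C(=O)[C@@]2(C)C[C@H]3[C@@]2(CC[C@]3(C)O)[C@@]2(C)CCCC(C)(C)[C@H]12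
F3 | step 13 | diosphenol carbinol (6,13-dihydroxy-5-en-7-one, 13S) | OC1=C2C(C)(C)CCC[C@]2(C)[C@@]3(CC[C@](C)(O)[C@H]3C5)[C@@]5(C)C1=O
F4 | step 12 | 2-[(1S,2S)-2-(6-formyl-1,4-dioxaspiro[4.4]non-6-en-7-yl)-2,6,6-trimethylcyclohexyl]-N-methoxy-N-methylacetamide | O=CC1=C(CCC12OCCO2)[C@@]3(C)CCCC(C)(C)[C@@H]3CC(=O)N(C)OC
F5 | step 12 | 2-[(1S,2S)-2-{6-[(Z)-2-iodoprop-1-enyl]-1,4-dioxaspiro[4.4]non-6-en-7-yl}-2,6,6-trimethylcyclohexyl]-N-methoxy-N-methylacetamide | C/C(I)=C/C1=C(CCC12OCCO2)[C@@]3(C)CCCC(C)(C)[C@@H]3CC(=O)N(C)OC
F6 | step 12 | 2-[(1S,2S)-2-{6-[(Z)-2-iodoprop-1-enyl]-1,4-dioxaspiro[4.4]non-6-en-7-yl}-2,6,6-trimethylcyclohexyl]acetaldehyde | C/C(I)=C/C1=C(CCC12OCCO2)[C@@]3(C)CCCC(C)(C)[C@@H]3CC=O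
F7 | step 12 | ring A–fused cis,cis-cycloocta-2,4-dienol (C7 carbinol of 17, both epimers) | C1C(O)/C(C)=C\C2=C(CCC23OCCO3)[C@@]2(C)CCCC(C)(C)[C@H]12
F8 | step 15 | trimethylsilyl enol ether of 19 (C6=C7) | C1=C(O[Si](C)(C)C)[C@@]2(C)C[C@H]3[C@@]2(CCC34OCCO4)[C@@]2(C)CCCC(C)(C)[C@H]12
F9 | step 15 | 6α-hydroxy derivative of 19 | O[C@H]1C(=O)[C@@]2(C)C[C@H]3[C@@]2(CCC34OCCO4)[C@@]2(C)CCCC(C)(C)[C@H]12
F0 | step 20 | none | none
F0 | step 19 | none | none
A1 | alternative 1 | (Z)-tert-butyl[(4,8-dimethylnona-1,3,7-trien-2-yl)oxy]dimethylsilane (the Z isomer is the one required if the ester is endo) | C=C(O[Si](C)(C)C(C)(C)C)/C=C(C)\CCC=C(C)C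
A2 | alternative 1 | methyl 2-methyl-4-(2-methyl-1,3-dioxolan-2-yl)cyclobut-1-ene-1-carboxylate | COC(=O)C1=C(C)C[C@@H]1C2(C)OCCO2
A3 | alternative 1 | Diels–Alder adduct, bicyclo[4.2.0]octene with C6 enol silane | C1C(O[Si](C)(C)C(C)(C)C)=C[C@](C)(CCC=C(C)C)[C@]2(C(=O)OC)[C@@H](C3(C)OCCO3)C[C@]12C
A4 | alternative 2 | α-diazo-β-keto ester on the 9α-H decalin (C8 with CH3 and CH2OTBS) | C1C(=O)[C@@](C)(CO[Si](C)(C)C(C)(C)C)[C@H](CCC(=O)C(=[N+]=[N-])C(=O)OC)[C@@]2(C)CCCC(C)(C)[C@H]12
A5 | alternative 2 | spiro β-keto ester from C9–H insertion | C1C(=O)[C@@](C)(CO[Si](C)(C)C(C)(C)C)[C@]2(CCC(=O)[C@@H]2C(=O)OC)[C@@]3(C)CCCC(C)(C)[C@H]13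
A6 | alternative 3 | fused α-diazocyclopentanone (C7 and C13 as dioxolanes) | C1C2(OCCO2)[C@@]3(C)C(=[N+]=[N-])C(=O)[C@H]4[C@@]3(CCC45OCCO5)[C@@]3(C)CCCC(C)(C)[C@H]13
A7 | alternative 3 | cyclobutane C15 methyl ester from Wolff contraction | C1C2(OCCO2)[C@@]3(C)[C@H](C(=O)OC)[C@H]4[C@@]3(CCC45OCCO5)[C@@]3(C)CCCC(C)(C)[C@H]13
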